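## Structural features

The target, 6,7-dihydroxy-5-[(7-hydroxy-2-oxo-2H-chromen-6-yl)oxy]-2H-chromen-2-one, consists of two coumarins joined by one diaryl ether oxygen. In the first half (benzo ring A fused to pyranone ring C) the ether oxygen is O6 and sits next to a free 7-hydroxyl. In the second half (benzo ring B fused to pyranone ring D) the same oxygen is attached to C5 and is followed by hydroxyls on C6 and C7. The molecule has no stereocentre and is achiral, so nothing configurational has to be set or preserved. The fragile groups are the two lactones, which open with hydroxide or alkoxide and accept nucleophiles at C4, and the free catechol of ring B, which is oxidised easily once liberated, above all in base. The real difficulty is ring B: it carries five substituents (carbon at C4a, aryloxy at C5, oxygen at C6, C7 and C8a, hydrogen only at C8), and the ether oxygen on C5 is flanked by C4a and the oxygenated C6, so a late ether coupling would have to occur at a doubly ortho-substituted position and a late oxygenation cannot be steered to C5 with confidence. The key step uses the fact that the pair C4a–C5 of ring B, with the one-carbon branch that becomes C4 and the aryloxy group, is an aryl ynol ether in disguise, while C6, C7, C8 and C8a with their three oxygens are the four ring carbons of a 2,3-dialkoxycyclobutenone. Ring A and ring C need not be built, since they are present in esculetin.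

## Logic of the disconnections

20 from 19. No skeletal bond is cut; the three phenolic hydrogens of 20 are replaced by methyl groups. This keeps the oxidation-prone catechol and the acidic phenols masked through every thermal, basic and radical step, and one reagent removes all three groups at the end. The forward step must cleave three aryl O–CH3 bonds, one of them flanked on both sides, without touching the diaryl ether or either lactone; a Lewis acid with acidic work-up fits and keeps the catechol away from base.

19 from 16. In ring D the lactone bond O1–C2 and the double bond C3=C4 are cut. C2 and C3 leave as a stabilised two-carbon ester ylide and the ortho-hydroxy aldehyde 16 remains, with 17 and 18 as open-chain stages in between. The gain is that ring D becomes a single carbon substituent on ring B. The forward step needs olefination of a di-ortho-substituted aldehyde and E to Z isomerisation before the lactone can close.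

16 from 15. The formyl carbon (future C4) is masked as a diethyl acetal. An acetal does not conjugate with the alkyne in the key step and so leaves the polarisation of the ynol ether to the oxygen alone. The forward step is a mild hydrolysis, helped by the neighbouring hydroxyl.

15 from 4 and 10. Ring B is cut at C4a–C8a and at C5–C6; the bond C8–C8a is a bond of 4 that opens and re-forms on the way (11 to 14). This is the simplifying cut: the pentasubstituted arene and the hindered ether both disappear, the ether oxygen is now carried by an unhindered phenol derivative, and every atom of 4 and 10 ends up in 15. Atom mapping of 4 and 10 onto ring B confirms the substitution pattern of 15, so no structure needs correcting. The forward step demands one orientation of the ketene–alkyne addition and thermal survival of an aryl ynol ether, an acetal and a lactone.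

10 from 6 and 8. The bond between O6 of ring A and the alkyne carbon is cut, and the triple bond is traced back to a 1,1-dibromoalkene, with 9 in between. Direct substitution of a 1-bromoalkyne by the phenoxide is not relied on, because phenoxides are expected to add across a bromoalkyne at the carbon remote from bromine, which would attach the oxygen to the wrong alkyne carbon. The forward step needs a vinylic C–O coupling that keeps the acetal and a dehydrobromination that spares the lactone.

8 from 7. The C=C bond is cut back to an aldehyde and a dibromomethylene unit. The forward step is a dibromo-olefination under buffered conditions so that the acetal is kept.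

6 from 5. The O7–CH3 bond is cut. The forward step must distinguish the two phenols of 5; the higher acidity of the 7-hydroxyl, which is conjugated with the lactone carbonyl, provides the handle.

4 from 3, 2 and 1. The two C4–H bonds of 4 are traced back to a carbonyl: one hydrogen comes from hydride addition to 1 (giving 2), the other from removal of the resulting hydroxyl through its thiocarbonyl derivative 3. The gain is a cheap, symmetric four-carbon starting material that already holds both methoxy groups. The C–O cleavage must avoid acid, which would ionise C4–O and rearrange the ring to a cyclobutenedione; a neutral radical deoxygenation is therefore chosen.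

## Other disconnections considered

Alternative 1: The cut is at O1–C8a in both pyranone rings, C and D, so the precursor is the bis-acrylic acid A2, (2E)-3-(2-{5-[(1E)-2-carboxyethenyl]-2-methoxyphenoxy}-3,4-dimethoxyphenyl)prop-2-enoic acid. In the forward key step a flavin photocatalyst under blue light and oxygen would isomerise each arm to Z and then join each carboxylate oxygen to the neighbouring arene carbon, giving the trimethyl ether A1, which is the same compound as 19.
- In its favour: A2 should be reachable in two operations from benzaldehyde-level materials (an ether coupling on an aryl halide activated by an ortho-formyl group, then a double Knoevenagel–Doebner condensation). The hindered ether is made at the easiest stage, both lactones arise in one flask, and oxygen is the only stoichiometric oxidant.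
- Against it here: the arm on ring A has two free ortho positions, and closure must go to the one para to the ether oxygen and not to the one between the arm and the ether. Two oxidative C–O bond formations must succeed on one molecule, the second on a substrate that already contains a light-absorbing coumarin, and a trioxygenated arene must not be over-oxidised.
- Comparison: in step economy this alternative is clearly the better plan (about four steps against ten), and in handling the hindered ether it is at least the equal. The chosen plan is better in that every substituent of ring B is fixed by the two components, so no positional question on an arene arises, and no oxidant is needed. Mechanistically both key steps stretch known reaction types; the photochemical lactonisation is better established for simple cinnamic acids, the benzannulation better defined in its regiochemistry.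

Alternative 2: Ring A is cut at C8–C8a and traced back to the 2-pyranone A4, ethyl 5-[(6,7-dimethoxy-2-oxo-2H-chromen-5-yl)oxy]-6-methyl-2-oxo-2H-pyran-3-carboxylate. In the forward key step an alkoxide would open the pyranone at its lactone carbonyl, the liberated methyl ketone would be enolised at the methyl group, and intramolecular Claisen condensation onto an ester carbon followed by enolisation would give the resorcylate A3, ethyl 5-[(6,7-dimethoxy-2-oxo-2H-chromen-5-yl)oxy]-2,4-dihydroxybenzoate.
- In its favour: anionic ring transformations of this kind are dependable, every substituent of ring A follows from the pyranone, and the two hydroxyls of A3 are already the future O1 and the free 7-hydroxyl.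
- Against it: the ether oxygen must come from 5-hydroxy-6,7-dimethoxy-2H-chromen-2-one A5, a phenol whose regioselective preparation is a positional problem of its own, so the real difficulty (ring B) is only moved into a starting material. The alkoxide also opens the lactone of ring D, which must re-close with retention of the Z geometry, and the ester of A3 must still be brought to the aldehyde level before ring C can be closed.
- Comparison: on the security of the key step this alternative is the better one, since its reaction type is established and the benzannulation is not. On structure the chosen plan fits the target better, because it builds the pentasubstituted ring B and takes ring A ready-made from 5, while this alternative builds the simple ring and needs the difficult one as an input. In step count it would at best equal the chosen plan once A5 has to be made.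

Alternative 3: Ring A is cut at C5–C6 and C4a–C8a, which gives the bis-silyl dienol ether A7, 5-({4-methoxy-2,4-bis[(trimethylsilyl)oxy]buta-1,3-dien-1-yl}oxy)-6,7-dimethoxy-2H-chromen-2-one, and an alkynoic thioester. Forward, a Diels–Alder addition in which the aryloxy-bearing diene terminus bonds to the β-carbon of the ynoate, followed by loss of methanol and desilylation, would give thioester A6, S-ethyl 5-[(6,7-dimethoxy-2-oxo-2H-chromen-5-yl)oxy]-2,4-dihydroxybenzenecarbothioate.
- In its favour: the regiochemistry of cycloadditions of 1,3-bis(silyloxy)dienes is reliable, the conditions are neutral and spare the lactone of ring D, and the thioester can be reduced directly to the aldehyde needed for a Wittig lactonisation.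
- Against it: it needs the same phenol A5 as alternative 2. The diene must be made by double enolisation of an aryloxy acetoacetate next to a base-sensitive lactone, a substituent on the reacting diene terminus slows the cycloaddition, and the diene is moisture-sensitive.
- Comparison: in logic this is the mirror image of the chosen plan, since in both the ether oxygen rides on a polarised π-component and the arene is made around it. In predictability of the cycloaddition it is the equal or the better. The chosen plan keeps the advantage in starting materials (5 instead of A5) and in atom economy of the ring-forming step, since nothing is lost; in steps after ring formation the two are about equal.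

Key step: step 7

Assumption: 2,2-diethoxyacetaldehyde (7) is taken as a commercial reagent; 6 can also be bought, in which case step 4 falls away.

## Route

Step 1
Reactants: 1 dimethyl squarate (3,4-dimethoxycyclobut-3-ene-1,2-dione)
Product: 2 rac-4-hydroxy-2,3-dimethoxycyclobut-2-en-1-one
Conditions: LiAlH(Ot-Bu)3 (1.05 equiv), THF, −78 to −20 °C; aq. NaHCO3
Reagents that add atoms: none
Why: 1,2-Reduction of one squarate carbonyl by a hindered aluminium hydride should stop at the mono-adduct because the remaining carbonyl is a vinylogous ester; the carbinol centre forms as a racemate and is removed in step 3.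

Step 2
Reactants: 2 rac-4-hydroxy-2,3-dimethoxycyclobut-2-en-1-one
Product: 3 rac-O-(2,3-dimethoxy-4-oxocyclobut-2-en-1-yl) 1H-imidazole-1-carbothioate
Conditions: 1,1'-thiocarbonyldiimidazole, DMAP (cat.), CH2Cl2, rt
Reagents that add atoms: 1,1'-thiocarbonyldiimidazole, S=C(n1ccnc1)n1ccnc1
Why: Thioacylation of the secondary alcohol under neutral conditions gives the derivative needed for a Barton–McCombie deoxygenation; acid, which would ionise C4–O and rearrange the ring to a cyclobutenedione, is avoided.

Step 3
Reactants: 3 rac-O-(2,3-dimethoxy-4-oxocyclobut-2-en-1-yl) 1H-imidazole-1-carbothioate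
Product: 4 2,3-dimethoxycyclobut-2-en-1-one
Conditions: (Me3Si)3SiH, AIBN (cat.), PhMe, 80 °C
Reagents that add atoms: none
Why: Barton–McCombie radical deoxygenation with a tin-free silane: the silyl radical adds to sulfur, C4–O breaks, and hydrogen-atom transfer to the less hindered, hydrogen-bearing terminus C4 of the delocalised oxocyclobutenyl radical should keep the tetrasubstituted dialkoxy enone; the C4 stereocentre disappears.

Step 4
Reactants: 5 esculetin (6,7-dihydroxy-2H-chromen-2-one)
Product: 6 6-hydroxy-7-methoxy-2H-chromen-2-one
Conditions: MeI (1.05 equiv), Li2CO3 (1.0 equiv), DMF, rt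
Reagents that add atoms: iodomethane, CI
Why: The 7-hydroxyl is conjugated with the lactone carbonyl and is the more acidic phenol, so one equivalent of weak base should form the 7-phenoxide selectively and Williamson methylation then gives the 7-methyl ether.

Step 5
Reactants: 7 2,2-diethoxyacetaldehyde
Product: 8 1,1-dibromo-3,3-diethoxyprop-1-ene
Conditions: CBr4, PPh3, Et3N, CH2Cl2, 0 °C
Reagents that add atoms: tetrabromomethane, BrC(Br)(Br)Br
Why: Ramirez dibromo-olefination of an aldehyde (first stage of the Corey–Fuchs sequence); triethylamine buffers the acidic phosphorus by-products so that the acetal survives.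

Step 6
Reactants: 6 6-hydroxy-7-methoxy-2H-chromen-2-one; 8 1,1-dibromo-3,3-diethoxyprop-1-ene
Product: 10 6-[(3,3-diethoxyprop-1-yn-1-yl)oxy]-7-methoxy-2H-chromen-2-one, via bromo enol ether 9 (not isolated)
Conditions: CuI (10 mol%), 2,2'-bipyridine (20 mol%), K3PO4, PhMe, 110 °C; then t-BuOK, 1,4-dioxane, rt
Reagents that add atoms: none
Why: Copper-catalysed vinylic C–O coupling of a phenol with a 1,1-dibromoalkene should replace the bromide trans to the substituent and give the Z-bromo enol ether 9, whose vinylic hydrogen is anti to bromine; tert-butoxide then effects E2 dehydrobromination to the ynol ether.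

Step 7
Reactants: 4 2,3-dimethoxycyclobut-2-en-1-one; 10 6-[(3,3-diethoxyprop-1-yn-1-yl)oxy]-7-methoxy-2H-chromen-2-one
Product: 15 6-[6-(diethoxymethyl)-5-hydroxy-2,3-dimethoxyphenoxy]-7-methoxy-2H-chromen-2-one, via vinylketene 11 (not isolated), via cycloadduct cyclobutenone 12 (not isolated), via dienylketene 13 (not isolated), via cyclohexadienone 14 (not isolated)
Conditions: PhMe, sealed tube, Ar, 110 °C then 140 °C (4 in slight excess, added in portions)
Reagents that add atoms: none
Why: Proposed new method: heating should open 4 by conrotatory four-electron ring opening to vinylketene 11, whose electrophilic carbonyl carbon is attacked by the acetal-bearing alkyne carbon of 10 (made nucleophilic by donation from the aryloxy oxygen), so that [2+2] cycloaddition gives cyclobutenone 12 with the new bonds C4a–C8a and C5–C6. Ring opening of 12 should turn the donor methoxy group on the quaternary carbon outward and the methoxyvinyl group inward, giving dienylketene 13 with the Z geometry needed for closure. Ring B is then closed by a disrotatory six-electron electrocyclisation that re-forms C8–C8a (14), and tautomerisation at C8 gives phenol 15. The closest known reaction type is the thermal benzannulation of cyclobutenones with alkoxy- or silyloxyalkynes through vinylketenes (Danheiser benzannulation); neither a 2,3-dialkoxycyclobutenone nor an acetal-bearing aryl ynol ether has been used in it. No stereocentre is formed in 15; the quaternary centre of 12 is transient and racemic. The selectivity needed is the orientation of the ketene–alkyne addition, and it is secured by the polarisation of the ynol ether, which places the new hydroxyl (future O1) ortho to the acetal carbon (future C4) and the aryloxy group on C5. The aryloxy group has no hydrogen that could be lost in a retro-ene reaction, so the thermal breakdown that limits alkyl ynol ethers cannot occur.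

Step 8
Reactants: 15 6-[6-(diethoxymethyl)-5-hydroxy-2,3-dimethoxyphenoxy]-7-methoxy-2H-chromen-2-one
Product: 16 6-hydroxy-3,4-dimethoxy-2-[(7-methoxy-2-oxo-2H-chromen-6-yl)oxy]benzaldehyde
Conditions: PPTS (cat.), acetone–H2O, rt
Reagents that add atoms: water, O
Why: Acid-catalysed acetal hydrolysis; the ortho-hydroxyl assists ionisation, so mild acid should suffice and the diaryl ether and the lactone stay untouched.

Step 9
Reactants: 16 6-hydroxy-3,4-dimethoxy-2-[(7-methoxy-2-oxo-2H-chromen-6-yl)oxy]benzaldehyde
Product: 19 6,7-dimethoxy-5-[(7-methoxy-2-oxo-2H-chromen-6-yl)oxy]-2H-chromen-2-one, via E-cinnamate 17 (not isolated), via Z-cinnamate 18 (not isolated)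
Conditions: Ph3P=CHCO2Et, PhNEt2, reflux
Reagents that add atoms: ethyl (triphenylphosphoranylidene)acetate, CCOC(=O)C=P(c1ccccc1)(c1ccccc1)c1ccccc1
Why: Wittig olefination of a salicylaldehyde with a stabilised ylide, then thermal E to Z isomerisation and lactonisation with loss of ethanol (Wittig lactonisation) should close ring D; the high-boiling amine supplies the temperature for the isomerisation.

Step 10
Reactants: 19 6,7-dimethoxy-5-[(7-methoxy-2-oxo-2H-chromen-6-yl)oxy]-2H-chromen-2-one
Product: 20 6,7-dihydroxy-5-[(7-hydroxy-2-oxo-2H-chromen-6-yl)oxy]-2H-chromen-2-one
Conditions: BBr3, CH2Cl2, −78 °C to rt; then MeOH, H2O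
Reagents that add atoms: none
Why: Lewis-acid cleavage of aryl methyl ethers: BBr3 binds each methoxy oxygen and bromide removes the methyl group by SN2, a standard demethylation of methoxycoumarins that leaves diaryl ethers and lactones intact; the acidic work-up protects the catechol.

## Compound list

1 | dimethyl squarate (3,4-dimethoxycyclobut-3-ene-1,2-dione) | COC1=C(OC)C(=O)C1=O | starting material
2 | rac-4-hydroxy-2,3-dimethoxycyclobut-2-en-1-one | COC1=C(OC)C(=O)C1O | intermediate
3 | rac-O-(2,3-dimethoxy-4-oxocyclobut-2-en-1-yl) 1H-imidazole-1-carbothioate | COC1=C(OC)C(=O)C1OC(=S)n1ccnc1 | intermediate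
4 | 2,3-dimethoxycyclobut-2-en-1-one | COC1=C(OC)C(=O)C1 | intermediate
5 | esculetin (6,7-dihydroxy-2H-chromen-2-one) | O=c1ccc2cc(O)c(O)cc2o1 | starting material
6 | 6-hydroxy-7-methoxy-2H-chromen-2-one | COc1cc2oc(=O)ccc2cc1O | intermediate
7 | 2,2-diethoxyacetaldehyde | CCOC(OCC)C=O | starting material
8 | 1,1-dibromo-3,3-diethoxyprop-1-ene | CCOC(OCC)C=C(Br)Br | intermediate
9 | 6-{[(1Z)-1-bromo-3,3-diethoxyprop-1-en-1-yl]oxy}-7-methoxy-2H-chromen-2-one | CCOC(OCC)/C=C(\Br)Oc1cc2ccc(=O)oc2cc1OC | intermediate
10 | 6-[(3,3-diethoxyprop-1-yn-1-yl)oxy]-7-methoxy-2H-chromen-2-one | CCOC(OCC)C#COc1cc2ccc(=O)oc2cc1OC | intermediate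
11 | 2,3-dimethoxybuta-1,3-dien-1-one | O=C=C(OC)C(OC)=C | intermediate
12 | rac-2-(diethoxymethyl)-4-methoxy-4-(1-methoxyethenyl)-3-[(7-methoxy-2-oxo-2H-chromen-6-yl)oxy]cyclobut-2-en-1-one | C=C(OC)C1(OC)C(=O)C(C(OCC)OCC)=C1Oc1cc2ccc(=O)oc2cc1OC | intermediate
13 | (3Z)-2-(diethoxymethyl)-4,5-dimethoxy-3-[(7-methoxy-2-oxo-2H-chromen-6-yl)oxy]hexa-1,3,5-trien-1-one | O=C=C(C(OCC)OCC)/C(Oc1cc2ccc(=O)oc2cc1OC)=C(OC)\C(OC)=C | intermediate
14 | 2-(diethoxymethyl)-4,5-dimethoxy-3-[(7-methoxy-2-oxo-2H-chromen-6-yl)oxy]cyclohexa-2,4-dien-1-one | CCOC(OCC)C1=C(Oc2cc3ccc(=O)oc3cc2OC)C(OC)=C(OC)CC1=O | intermediate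
15 | 6-[6-(diethoxymethyl)-5-hydroxy-2,3-dimethoxyphenoxy]-7-methoxy-2H-chromen-2-one | CCOC(OCC)c1c(O)cc(OC)c(OC)c1Oc1cc2ccc(=O)oc2cc1OC | intermediate
16 | 6-hydroxy-3,4-dimethoxy-2-[(7-methoxy-2-oxo-2H-chromen-6-yl)oxy]benzaldehyde | O=Cc1c(O)cc(OC)c(OC)c1Oc1cc2ccc(=O)oc2cc1OC | intermediate
17 | ethyl (2E)-3-{6-hydroxy-3,4-dimethoxy-2-[(7-methoxy-2-oxo-2H-chromen-6-yl)oxy]phenyl}prop-2-enoate | CCOC(=O)/C=C/c1c(O)cc(OC)c(OC)c1Oc1cc2ccc(=O)oc2cc1OC | intermediate
18 | ethyl (2Z)-3-{6-hydroxy-3,4-dimethoxy-2-[(7-methoxy-2-oxo-2H-chromen-6-yl)oxy]phenyl}prop-2-enoate | CCOC(=O)/C=C\c1c(O)cc(OC)c(OC)c1Oc1cc2ccc(=O)oc2cc1OC | intermediate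
19 | 6,7-dimethoxy-5-[(7-methoxy-2-oxo-2H-chromen-6-yl)oxy]-2H-chromen-2-one | COc1cc2oc(=O)ccc2cc1Oc1c(OC)c(OC)cc2oc(=O)ccc12 | intermediate
20 | 6,7-dihydroxy-5-[(7-hydroxy-2-oxo-2H-chromen-6-yl)oxy]-2H-chromen-2-one | O=c1ccc2cc(Oc3c(O)c(O)cc4oc(=O)ccc34)c(O)cc2o1 | target

## Step count and least certain steps

Total: 10 steps. Longest linear sequence: 7 steps (steps 1, 2, 3, 7, 8, 9, 10).

Step 7 (key step). The cycloaddition between the donor-substituted vinylketene and the only moderately nucleophilic aryl ynol ether may be slower than self-condensation of the ketene or acylation of the product phenol by it, so that 4 is consumed without ring B being formed. Fallback with known chemistry, from 6 back to 19: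
- Ullmann ether coupling of 6 with commercial 2-bromo-3,4-dimethoxybenzaldehyde (CuI, N,N-dimethylglycine, Cs2CO3, 1,4-dioxane, 100 °C), the ortho-formyl group activating the bromide, should give 3,4-dimethoxy-2-[(7-methoxy-2-oxo-2H-chromen-6-yl)oxy]benzaldehyde F1.
- Knoevenagel–Doebner condensation with malonic acid (pyridine, piperidine cat., 90 °C) should give (2E)-3-{3,4-dimethoxy-2-[(7-methoxy-2-oxo-2H-chromen-6-yl)oxy]phenyl}prop-2-enoic acid F2.
- Flavin-photocatalysed oxidative lactonisation (riboflavin cat., O2, blue light, MeCN–MeOH), a reaction type known for electron-rich cinnamic acids, at the only free ortho position of F2 closes ring D and returns to the route at 19.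

Step 3. Hydrogen-atom transfer may occur at the methoxy-bearing end of the delocalised radical instead of at C4 (poor site selectivity); an allylic thiono-to-thiolo shift of 3 beforehand would not matter, since both forms fragment to the same radical. Fallback, from 3 back to 4, replacing kinetic site selectivity by thermodynamic control:
- The reduction is run as before and the transposed enone, rac-3,4-dimethoxycyclobut-2-en-1-one F3, is not separated.
- The crude mixture is treated with methanol, trimethyl orthoformate and catalytic TsOH, which should add methanol to either enone and give the common ketal rac-2,3,3-trimethoxycyclobutan-1-one F4.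
- Warming F4 in toluene with a trace of acid while methanol distils off should re-form the enone with both methoxy groups on the double bond, 4.

Step 6. tert-Butoxide may open the lactone of ring C in competition with dehydrobromination, or the acetal oxygen atoms may bind copper and stall the coupling. Fallback, from 6 back to 10, forming the C–O bond by SN2 and the alkyne by triflate elimination at low temperature:
- Bromination of commercial 1,1-diethoxypropan-2-one (Br2, EtOH, 0 °C) gives 3-bromo-1,1-diethoxypropan-2-one F5.
- O-Alkylation of 6 with F5 (K2CO3, acetone, rt) gives 6-(3,3-diethoxy-2-oxopropoxy)-7-methoxy-2H-chromen-2-one F6.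
- Enolisation on the aryloxy side and triflation (KN(SiMe3)2, PhNTf2, THF, −78 °C) gives (1Z)-3,3-diethoxy-1-[(7-methoxy-2-oxo-2H-chromen-6-yl)oxy]prop-1-en-2-yl trifluoromethanesulfonate F7.
- A second equivalent of KN(SiMe3)2 at −78 °C removes the vinylic hydrogen anti to the triflate and gives 10.

Step 9. Olefination of the di-ortho-substituted, electron-rich aldehyde may be slow and E to Z isomerisation incomplete, so that the reaction stalls at the E-cinnamate under prolonged thermal stress. Fallback, from 16 back to 19, reversing the order of bond formation (Perkin coumarin synthesis):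
- Acetylation of the phenol (Ac2O, Et3N, rt) gives 2-formyl-4,5-dimethoxy-3-[(7-methoxy-2-oxo-2H-chromen-6-yl)oxy]phenyl acetate F8.
- Heating F8 with NaOAc in Ac2O (160 °C) brings about intramolecular aldol condensation of the acetate onto the formyl group; this can only give the cis ring and leads to 19 without an alkene isomerisation.

## Further compounds

F1 | step 7 | 3,4-dimethoxy-2-[(7-methoxy-2-oxo-2H-chromen-6-yl)oxy]benzaldehyde | O=Cc1ccc(OC)c(OC)c1Oc1cc2ccc(=O)oc2cc1OC
F2 | step 7 | (2E)-3-{3,4-dimethoxy-2-[(7-methoxy-2-oxo-2H-chromen-6-yl)oxy]phenyl}prop-2-enoic acid | OC(=O)/C=C/c1ccc(OC)c(OC)c1Oc1cc2ccc(=O)oc2cc1OC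
F3 | step 3 | rac-3,4-dimethoxycyclobut-2-en-1-one | COC1C(=O)C=C1OC
F4 | step 3 | rac-2,3,3-trimethoxycyclobutan-1-one | COC1C(=O)CC1(OC)OC
F5 | step 6 | 3-bromo-1,1-diethoxypropan-2-one | CCOC(OCC)C(=O)CBr
F6 | step 6 | 6-(3,3-diethoxy-2-oxopropoxy)-7-methoxy-2H-chromen-2-one | CCOC(OCC)C(=O)COc1cc2ccc(=O)oc2cc1OC
F7 | step 6 | (1Z)-3,3-diethoxy-1-[(7-methoxy-2-oxo-2H-chromen-6-yl)oxy]prop-1-en-2-yl trifluoromethanesulfonate | CCOC(OCC)/C(OS(=O)(=O)C(F)(F)F)=C/Oc1cc2ccc(=O)oc2cc1OC
F8 | step 9 | 2-formyl-4,5-dimethoxy-3-[(7-methoxy-2-oxo-2H-chromen-6-yl)oxy]phenyl acetate | CC(=O)Oc1cc(OC)c(OC)c(Oc2cc3ccc(=O)oc3cc2OC)c1C=O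
A1 | alternative 1 | 6,7-dimethoxy-5-[(7-methoxy-2-oxo-2H-chromen-6-yl)oxy]-2H-chromen-2-one | COc1cc2oc(=O)ccc2cc1Oc1c(OC)c(OC)cc2oc(=O)ccc12
A2 | alternative 1 | (2E)-3-(2-{5-[(1E)-2-carboxyethenyl]-2-methoxyphenoxy}-3,4-dimethoxyphenyl)prop-2-enoic acid | OC(=O)/C=C/c1ccc(OC)c(Oc2c(OC)c(OC)ccc2/C=C/C(=O)O)c1
A3 | alternative 2 | ethyl 5-[(6,7-dimethoxy-2-oxo-2H-chromen-5-yl)oxy]-2,4-dihydroxybenzoate | CCOC(=O)c1cc(Oc2c(OC)c(OC)cc3oc(=O)ccc23)c(O)cc1O
A4 | alternative 2 | ethyl 5-[(6,7-dimethoxy-2-oxo-2H-chromen-5-yl)oxy]-6-methyl-2-oxo-2H-pyran-3-carboxylate | CCOC(=O)c1cc(Oc2c(OC)c(OC)cc3oc(=O)ccc23)c(C)oc1=O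
A5 | alternative 2 | 5-hydroxy-6,7-dimethoxy-2H-chromen-2-one | COc1cc2oc(=O)ccc2c(O)c1OC
A6 | alternative 3 | S-ethyl 5-[(6,7-dimethoxy-2-oxo-2H-chromen-5-yl)oxy]-2,4-dihydroxybenzenecarbothioate | CCSC(=O)c1cc(Oc2c(OC)c(OC)cc3oc(=O)ccc23)c(O)cc1O
A7 | alternative 3 | 5-({4-methoxy-2,4-bis[(trimethylsilyl)oxy]buta-1,3-dien-1-yl}oxy)-6,7-dimethoxy-2H-chromen-2-one | COC(O[Si](C)(C)C)=CC(O[Si](C)(C)C)=COc1c(OC)c(OC)cc2oc(=O)ccc12
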